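The synthesis rests on cutting the bond between benzylic C1 of the heptane chain and the ipso carbon of the catechol ring (para to O4). The key step exploits that C1 and C2 lie next to the oxygenated C3, so they can be the vinyl group of an acrolein aldol adduct: one-pot hydroboration/B-alkyl Suzuki–Miyaura coupling turns this once electrophilic terminus into a C1 nucleophile and joins it to a 4-bromocatechol dibenzyl ether, with both stereocentres already in place. The precursor is a vinyl carbinol acetate carrying the anti O3-acetyl/O5-H pair, made by Evans–Tishchenko reduction, which sets C5 and differentiates the two oxygens at once.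

Key step: step 3

Remark: chain atoms are numbered C1–C7 as in the target throughout (C1 bonded to the catechol ring, acetate on O3, free hydroxyl on O5), also where the systematic name of an intermediate numbers differently; compounds 1, 2 and 8 are taken as purchased.

Step 1
Reactants: 1 4-[4-(benzyloxy)phenyl]butan-2-one; 2 acrolein
Product: 5 (R)-1-[4-(benzyloxy)phenyl]-5-hydroxyhept-6-en-3-one, via enol borinate 3 (not isolated), via boron aldolate 4 (not isolated)
Conditions: (−)-Ipc2BCl, Et3N, Et2O, 0 °C; then 2, −78 to −20 °C; H2O2, MeOH, pH 7 buffer, 0 °C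
Reagents that add atoms: none
Why: Paterson boron aldol reaction: (−)-Ipc2BCl/Et3N should enolise the methyl ketone on its CH3 side to enol borinate 3, which adds 1,2 to acrolein through a cyclic boron-bound transition state in which the isopinocampheyl ligands (from (+)-α-pinene) steer the enolate to the re face of the aldehyde, so that oxidative cleavage of aldolate 4 should give the (R)-carbinol, the future C3.

Step 2
Reactants: 5 (R)-1-[4-(benzyloxy)phenyl]-5-hydroxyhept-6-en-3-one
Product: 7 (3R,5S)-7-[4-(benzyloxy)phenyl]-5-hydroxyhept-1-en-3-yl acetate, via hemiacetal 6 (not isolated)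
Conditions: SmI2 (30 mol%), MeCHO (6 equiv), THF, −10 °C
Reagents that add atoms: acetaldehyde (CC=O)
Why: Evans–Tishchenko reduction: the free carbinol oxygen O3 adds to acetaldehyde to give the samarium-bound hemiacetal 6, whose hydride is delivered intramolecularly to the ketone through a chair-like six-membered transition state organised by trivalent samarium, so the new C5 carbinol should be set anti to C3 while the acetyl group ends up only on O3.

Step 3
Reactants: 7 (3R,5S)-7-[4-(benzyloxy)phenyl]-5-hydroxyhept-1-en-3-yl acetate; 8 1,2-bis(benzyloxy)-4-bromobenzene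
Product: 10 (3S,5S)-1-[3,4-bis(benzyloxy)phenyl]-7-[4-(benzyloxy)phenyl]-5-hydroxyheptan-3-yl acetate, via bis-9-BBN adduct 9 (not isolated)
Conditions: 9-BBN (2.5 equiv), THF, 0 °C to rt; then 8, Pd(dppf)Cl2 (5 mol%), K3PO4, DMF, 50 °C; pH 7 buffer
Reagents that add atoms: none
Why: 9-BBN adds syn and anti-Markovnikov to the C1=C2 vinyl group of 7, placing boron on terminal C1 for steric reasons (the C3 acetoxy group is gamma to boron, so no beta-elimination path exists), and it also caps the O5 hydroxyl as a B-alkoxy-9-BBN, giving 9. Phosphate then forms the alkylborate, aryl bromide 8 adds oxidatively to zerovalent palladium generated from Pd(dppf)Cl2, the primary alkyl group passes from boron to palladium, and the wide-bite-angle dppf ligand favours reductive elimination over beta-hydride elimination, which forges the C1–aryl bond. The closest known reaction type is the B-alkyl Suzuki–Miyaura coupling (hydroboration/cross-coupling), in effect an anti-Markovnikov hydroarylation that unites two carbons which both began as electrophiles (the beta-carbon of acrolein and the aryl bromide carbon). No ring is closed and no stereocentre is created; C3 and C5 take part in no bond change and should keep their configuration (the descriptor at C3 changes from R to S only because the vinyl group becomes an alkyl chain). The step needs terminal regioselectivity in the hydroboration, secured by the bulk of 9-BBN at a monosubstituted alkene, and it needs the acetyl group to stay on O3, secured by the water-poor, non-nucleophilic base and by the temporary borinate on O5, which is hydrolysed only on work-up.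

Step 4
Reactants: 10 (3S,5S)-1-[3,4-bis(benzyloxy)phenyl]-7-[4-(benzyloxy)phenyl]-5-hydroxyheptan-3-yl acetate
Product: 11 (3S,5S)-1-(3,4-dihydroxyphenyl)-5-hydroxy-7-(4-hydroxyphenyl)heptan-3-yl acetate
Conditions: H2 (1 atm), 10% Pd/C, EtOAc, rt
Reagents that add atoms: none
Why: Hydrogenolysis of the three aryl benzyl ethers on palladium under neutral, aprotic conditions should leave the secondary acetate, the free carbinol and both stereocentres untouched, since no C–O bond of the chain is benzylic and no acid or base is present to trigger 1,3-acyl migration.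

Compound list
1 | 4-[4-(benzyloxy)phenyl]butan-2-one | CC(=O)CCc1ccc(OCc2ccccc2)cc1 | starting material
2 | acrolein (prop-2-enal) | C=CC=O | starting material
3 | O-diisopinocampheylboryl enolate of 1 on the CH3 side (isopinocampheyl groups from (+)-α-pinene) | C=C(CCc1ccc(OCc2ccccc2)cc1)OB([C@@H]1C[C@@H]2C[C@H]([C@H]1C)C2(C)C)[C@@H]1C[C@@H]2C[C@H]([C@H]1C)C2(C)C | intermediate
4 | O-diisopinocampheylboryl aldolate of 5, (R) at the carbinol carbon | C=C[C@@H](CC(=O)CCc1ccc(OCc2ccccc2)cc1)OB([C@@H]1C[C@@H]2C[C@H]([C@H]1C)C2(C)C)[C@@H]1C[C@@H]2C[C@H]([C@H]1C)C2(C)C | intermediate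
5 | (R)-1-[4-(benzyloxy)phenyl]-5-hydroxyhept-6-en-3-one | O[C@@H](C=C)CC(=O)CCc1ccc(OCc2ccccc2)cc1 | intermediate
6 | 1-hydroxyethyl hemiacetal at O3 of 5 (samarium-bound in the flask; hemiacetal carbon unassigned) | CC(O)O[C@@H](C=C)CC(=O)CCc1ccc(OCc2ccccc2)cc1 | intermediate
7 | (3R,5S)-7-[4-(benzyloxy)phenyl]-5-hydroxyhept-1-en-3-yl acetate (anti) | CC(=O)O[C@@H](C=C)C[C@@H](O)CCc1ccc(OCc2ccccc2)cc1 | intermediate
8 | 1,2-bis(benzyloxy)-4-bromobenzene | Brc1ccc(OCc2ccccc2)c(OCc2ccccc2)c1 | starting material
9 | (3S,5S)-7-[4-(benzyloxy)phenyl]-1-(9-borabicyclo[3.3.1]nonan-9-yl)-5-[(9-borabicyclo[3.3.1]nonan-9-yl)oxy]heptan-3-yl acetate | CC(=O)O[C@@H](CCB1C2CCCC1CCC2)C[C@@H](OB1C2CCCC1CCC2)CCc1ccc(OCc2ccccc2)cc1 | intermediate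
10 | (3S,5S)-1-[3,4-bis(benzyloxy)phenyl]-7-[4-(benzyloxy)phenyl]-5-hydroxyheptan-3-yl acetate | CC(=O)O[C@@H](CCc1ccc(OCc2ccccc2)c(OCc2ccccc2)c1)C[C@@H](O)CCc1ccc(OCc2ccccc2)cc1 | intermediate
11 | (3S,5S)-1-(3,4-dihydroxyphenyl)-5-hydroxy-7-(4-hydroxyphenyl)heptan-3-yl acetate | CC(=O)O[C@@H](CCc1ccc(O)c(O)c1)C[C@@H](O)CCc1ccc(O)cc1 | target

Total step count: 4. Longest linear sequence: 4 steps (1 → 5 → 7 → 10 → 11).

Steps most likely to fail

1. Step 3 (key step). Once phosphate meets the 1,3-hydroxy acetate, the acetyl group may migrate from O3 to O5 or be lost, and hydroboration next to the allylic acetate may stall, leaving alkene that zerovalent palladium could ionise. Fallback: the aryl–C1 bond is made before any acetate exists. The sequence sets out from aryl bromide 8. A Jeffery-type Heck reaction with allyl alcohol (Pd(OAc)2, Bu4NCl, NaHCO3, DMF, 80 °C) should give 3-[3,4-bis(benzyloxy)phenyl]propanal F1, by aryl transfer to the terminal alkene carbon, beta-hydride elimination towards the carbinol and tautomerisation. Enol borinate 3, prepared from 1 as in step 1, should add to F1 through the boron aldolate F2 and give, after oxidative work-up, (S)-7-[3,4-bis(benzyloxy)phenyl]-1-[4-(benzyloxy)phenyl]-5-hydroxyheptan-3-one F3; the attack is on the same re face, and the descriptor differs from that of 5 only because an alkyl chain replaces the vinyl group. Evans–Tishchenko reduction as in step 2 (SmI2, MeCHO, THF, −10 °C), through the hemiacetal F4, should then give 10, where the route is rejoined.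

2. Step 1. Methyl-ketone isopinocampheylboron enolates discriminate only moderately between the two faces of an aldehyde, so 5 may form with inadequate enantiomeric purity. Fallback: racemic aldol followed by enzymatic kinetic resolution, setting out from 1 and 2. LiN(iPr)2 in THF at −78 °C should give the lithium enolate F5; acrolein then gives the lithium aldolate F6 and, after NH4Cl quench, racemic 1-[4-(benzyloxy)phenyl]-5-hydroxyhept-6-en-3-one F7. Candida antarctica lipase B with vinyl acetate in MTBE should, by the Kazlauskas rule (vinyl as the medium group, the keto chain as the large group), acetylate the (S)-alcohol to (S)-7-[4-(benzyloxy)phenyl]-5-oxohept-1-en-3-yl acetate F8 and leave the (R)-alcohol. After chromatographic separation this alcohol is 5, where the route is rejoined.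

3. Step 2. Hydride transfer within the samarium hemiacetal may stall, retro-aldol cleavage may compete, or the acetyl group may scramble between O3 and O5 during isolation. Fallback: reduction and acetylation are separated, with O5 and the alkene locked in a temporary ring; the sequence sets out from 5. Evans–Saksena reduction (Me4NBH(OAc)3, MeCN–AcOH, −30 °C) should give the anti diol (3R,5S)-7-[4-(benzyloxy)phenyl]hept-1-ene-3,5-diol F9. Iodoetherification (I2, NaHCO3, MeCN, 0 °C), by 5-exo attack of O5 on C2, should give (3R,5S)-5-{2-[4-(benzyloxy)phenyl]ethyl}-2-(iodomethyl)oxolan-3-ol F10, in which only O3 is free (configuration at the iodomethyl-bearing carbon is immaterial). Acetylation (Ac2O, pyridine, rt) gives (3R,5S)-5-{2-[4-(benzyloxy)phenyl]ethyl}-2-(iodomethyl)oxolan-3-yl acetate F11. Zinc dust in AcOH–THF at rt should then reopen the ring by reductive beta-elimination, restoring the C1=C2 alkene and the O5 hydroxyl and giving 7, where the route is rejoined.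

Further compounds
F1 | step 3 | 3-[3,4-bis(benzyloxy)phenyl]propanal | O=CCCc1ccc(OCc2ccccc2)c(OCc2ccccc2)c1
F2 | step 3 | O-diisopinocampheylboryl aldolate of F3 (not isolated) | C(Cc1ccc(OCc2ccccc2)c(OCc2ccccc2)c1)[C@@H](CC(=O)CCc1ccc(OCc2ccccc2)cc1)OB([C@@H]1C[C@@H]2C[C@H]([C@H]1C)C2(C)C)[C@@H]1C[C@@H]2C[C@H]([C@H]1C)C2(C)C
F3 | step 3 | (S)-7-[3,4-bis(benzyloxy)phenyl]-1-[4-(benzyloxy)phenyl]-5-hydroxyheptan-3-one | O[C@@H](CCc1ccc(OCc2ccccc2)c(OCc2ccccc2)c1)CC(=O)CCc1ccc(OCc2ccccc2)cc1
F4 | step 3 | 1-hydroxyethyl hemiacetal of F3 (not isolated; hemiacetal carbon unassigned) | CC(O)O[C@@H](CCc1ccc(OCc2ccccc2)c(OCc2ccccc2)c1)CC(=O)CCc1ccc(OCc2ccccc2)cc1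
F5 | step 1 | lithium enolate of 1 on the CH3 side (not isolated) | [Li]OC(=C)CCc1ccc(OCc2ccccc2)cc1
F6 | step 1 | racemic lithium aldolate of F7 (not isolated) | [Li]OC(C=C)CC(=O)CCc1ccc(OCc2ccccc2)cc1
F7 | step 1 | racemic 1-[4-(benzyloxy)phenyl]-5-hydroxyhept-6-en-3-one | OC(C=C)CC(=O)CCc1ccc(OCc2ccccc2)cc1
F8 | step 1 | (S)-7-[4-(benzyloxy)phenyl]-5-oxohept-1-en-3-yl acetate | CC(=O)O[C@H](C=C)CC(=O)CCc1ccc(OCc2ccccc2)cc1
F9 | step 2 | (3R,5S)-7-[4-(benzyloxy)phenyl]hept-1-ene-3,5-diol | O[C@@H](C=C)C[C@@H](O)CCc1ccc(OCc2ccccc2)cc1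
F10 | step 2 | (3R,5S)-5-{2-[4-(benzyloxy)phenyl]ethyl}-2-(iodomethyl)oxolan-3-ol | O[C@@H]1C[C@H](CCc2ccc(OCc3ccccc3)cc2)OC1CI
F11 | step 2 | (3R,5S)-5-{2-[4-(benzyloxy)phenyl]ethyl}-2-(iodomethyl)oxolan-3-yl acetate | CC(=O)O[C@@H]1C[C@H](CCc2ccc(OCc3ccccc3)cc2)OC1CI
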